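The earlier runs and the new flask are calculated with made-up constants, noise included.

Thursday's run and Monday's run differ in c(starting material) by a factor of 2.24, yet at 4.00 h they stand at 9% and 11% target. That gap of 2 percentage points is little more than the scatter of 1.5 points per reading.

| setting | Thursday's | Monday's | Wednesday's | flask |
|---|---|---|---|---|
| starting material | 0.067 M | 0.15 M | 0.10 M | 0.10 M |
| reagent in the second phase | 0.20 M | 0.20 M | 0.30 M | 0.200 M |
| remark | run made earlier | run made earlier | run made earlier |  |
| time |  |  |  | 4.0 h |
| volume of the second phase over the first |  |  |  | 1.0 |

| run | time / h | target / % | starting material / % |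
|---|---|---|---|
| Thursday's | 0.250 | 2 | 101 |
| Thursday's | 0.833 | 2 | 100 |
| Thursday's | 1.33 | 1 | 98 |
| Thursday's | 2.00 | 4 | 94 |
| Thursday's | 3.00 | 5 | 94 |
| Thursday's | 4.00 | 9 | 87 |
| Monday's | 0.667 | 2 | 100 |
| Monday's | 1.33 | 5 | 98 |
| Monday's | 2.00 | 3 | 96 |
| Monday's | 2.50 | 6 | 97 |
| Monday's | 3.00 | 6 | 91 |
| Monday's | 4.00 | 11 | 86 |
| Wednesday's | 0.333 | 1 | 100 |
| Wednesday's | 1.00 | 2 | 97 |
| Wednesday's | 2.00 | 8 | 93 |
| Wednesday's | 3.00 | 10 | 87 |
| Wednesday's | 4.00 | 14 | 83 |

(readings scatter by 1.5 percentage points)

- in the second phase: reagent in the second phase; everything else is in the first
- charges count per volume of the first phase; a concentration in a rate is the amount of a species over the volume of its own phase; every rate counts per litre of the first phase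
- the analysis behind the earlier runs scatters by 1.5 percentage points, standard deviation
- the earlier runs hold the two phases in the same ratio of volumes as the flask asked about

- ash: doubling the amount of reagent in the second phase, all else as stated
- maple: doubling the transfer coefficient of the reagent in the second phase, all else as stated

- the target standing at 4.0 h, as a percentage of the starting material charged
- the change that raises the amount of target at 4.0 h, in percent of the starting material charged most ("none" if none brings more than 2 percentage points) (ash / maple / none)
- amount of target at 4.0 h, in percent of the starting material charged, after ash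

I turn the settings by hand, one at a time. Starting material first: the percentage barely follows its charge, so I put the flask, which lies between those runs, at their mean of 10.0%.

Reagent next: raising c(reagent in the second phase) from 0.20 M to 0.30 M gives 14% on Wednesday, which is a power of 0.830. Doubling it by ash would therefore bring the flask to 17.8% by my reckoning, a gain of 7.8 points.

Time last: I define the time exponent as the power of time that target follows between 2.00 h and 4.00 h. Summing the three runs, 15.0% becomes 34.0%, so the exponent reads 1.18. A value of 1 would mean target in proportion to time, and a value above 1 says that target more than doubles as the time doubles, which I read as the trace of an early lag, an induction period. I take the excess over 1 as the share that follows reagent supply, so maple, doubling the transfer coefficient, scales target by 1.13 and gains 1.3 points. That is less than ash gains, so I choose ash.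

The forecast gives 10%, ash and 18.5% after ash, noting that “The pooled curves are mildly convex”.

The flask gives 9.43%; ash adds 4.6 points and reaches 14.0%, while maple adds 2.7 points.

    reagent in the reaction phase ⇌ reagent in the second phase, rate k1*([reagent in the reaction phase] - [reagent in the second phase]/K1) per volume of the first phase (partition coefficient = 0.370, kL = 2.16 × 10⁻⁵ /s)
    starting material + reagent in the reaction phase → target (k = 2.77 × 10⁻⁴ /M/s)
    reagent in the reaction phase + target → over-reacted product (k = 0.00105 /M/s)
    reagent in the reaction phase ⇌ dormant form (K = 0.427, k = 1.82 × 10⁻⁴ /s)
    reagent in the reaction phase → decomposed reagent (k = 6.45 × 10⁻⁵ /s)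
    target ⇌ isomer of the product (K = 8.00, k = 2.45 × 10⁻⁶ /s)

In the flask, reagent in the reaction phase is made 1.61 times as fast as it is used at 1.54 h, and that ratio is 1.00 at 4.00 h. The flask's own target, 4.17% at 2.00 h and 9.43% at 4.0 h, gives a time exponent of 1.18. Carried back from the flask with 1.18, the neighbour stopped at 1.0 h should hold 1.84% target, and it holds 1.44%.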